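## Retrosynthetic overview

1. Gnetucleistol F ⇐ silyl ether cleavage ⇐ (E)-stilbene by Mizoroki–Heck coupling of a 5-vinyl-2,3-dihydrobenzofuran with 5-iodoresorcinol ⇐ methylenation of the 5-formyl compound 11.
2. Dihydrofuran ring of 11 ⇐ C2–O bond: enantioselective cycloisomerisation of the open 2,4'-dihydroxystilbene 9 through a p-quinone methide; this one ring closure sets C2 and C3.
3. 9 ⇐ Suzuki–Miyaura union (ring A–C3 bond) of 5-iodovanillin with (Z)-alkenyl bromide 6.
4. 6 ⇐ syringaldehyde by bromo-Wittig olefination, ester reduction and silylation.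
5. Ring order: the three benzene rings are bought; the dihydrofuran is the only ring made (step 5).

Assumption: the sense of induction of the new step 5 cannot be predicted with confidence; the TRIP enantiomer is chosen, on the result of the first run, to deliver the (2R,3S) product.

Abbreviations: TRIP = 3,3'-bis(2,4,6-triisopropylphenyl)-1,1'-binaphthalene-2,2'-diyl hydrogen phosphate; TBDPS = tert-butyldiphenylsilyl; pin = pinacolato; dppf = 1,1'-bis(diphenylphosphino)ferrocene.

## Route

Step 1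
Reactants: 1 syringaldehyde; 2 ethyl (triphenylphosphoranylidene)acetate
Product: 4 ethyl (Z)-2-bromo-3-(4-hydroxy-3,5-dimethoxyphenyl)prop-2-enoate, via bromo ylide 3 (not isolated)
Conditions: 2, NBS, CH2Cl2, −20 °C; then 1, 40 °C
Reagents that add atoms: N-bromosuccinimide, O=C1CCC(=O)N1Br
Why: NBS brominates the stabilised ylide to bromo ylide 3, and its Wittig olefination of the aldehyde is (Z)-selective (bromine cis to the aryl group); the phenol is too weak an acid to quench this ylide.

Step 2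
Reactants: 4 ethyl (Z)-2-bromo-3-(4-hydroxy-3,5-dimethoxyphenyl)prop-2-enoate
Product: 5 4-[(Z)-2-bromo-3-hydroxyprop-1-en-1-yl]-2,6-dimethoxyphenol
Conditions: i-Bu2AlH (3.5 equiv), CH2Cl2, −78 to 0 °C
Reagents that add atoms: none
Why: 1,2-reduction of the conjugated ester to the allylic alcohol by i-Bu2AlH at low temperature leaves the alkenyl bromide and the alkene geometry intact; one equivalent is consumed by the phenol.

Step 3
Reactants: 5 4-[(Z)-2-bromo-3-hydroxyprop-1-en-1-yl]-2,6-dimethoxyphenol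
Product: 6 4-[(Z)-2-bromo-3-{[tert-butyl(diphenyl)silyl]oxy}prop-1-en-1-yl]-2,6-dimethoxyphenol
Conditions: t-BuPh2SiCl (1.05 equiv), imidazole, CH2Cl2, 0 °C
Reagents that add atoms: tert-butyl(chloro)diphenylsilane, CC(C)(C)[Si](Cl)(c1ccccc1)c1ccccc1
Why: Silyl ether formation; the bulky chlorosilane takes the primary allylic hydroxyl much faster than the phenol flanked by two methoxy groups, and the acid-robust silyl ether later suppresses allylic ionisation.

Step 4
Reactants: 6 4-[(Z)-2-bromo-3-{[tert-butyl(diphenyl)silyl]oxy}prop-1-en-1-yl]-2,6-dimethoxyphenol; 7 5-iodovanillin (4-hydroxy-3-iodo-5-methoxybenzaldehyde)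
Product: 9 4-hydroxy-3-methoxy-5-[(E)-3-{[tert-butyl(diphenyl)silyl]oxy}-1-(4-hydroxy-3,5-dimethoxyphenyl)prop-1-en-2-yl]benzaldehyde (the two aryl groups cis), via ring A pinacol boronate 8 (not isolated)
Conditions: 7, B2pin2 (1.05 equiv), PdCl2(dppf), KOAc, dioxane, 85 °C; then 6, K3PO4, H2O, 85 °C
Reagents that add atoms: bis(pinacolato)diboron, CC1(C)OB(OC1(C)C)B1OC(C)(C)C(C)(C)O1 (its boron is carried only in 8)
Why: Miyaura borylation of the aryl iodide followed in the same flask by Suzuki–Miyaura coupling with the alkenyl bromide, which goes with retention of alkene geometry and tolerates free phenols and the aldehyde; the position of the bromine fixes the ring A–C3 bond regiochemistry.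

Step 5
Reactants: 9 4-hydroxy-3-methoxy-5-[(E)-3-{[tert-butyl(diphenyl)silyl]oxy}-1-(4-hydroxy-3,5-dimethoxyphenyl)prop-1-en-2-yl]benzaldehyde
Product: 11 (2R,3S)-3-({[tert-butyl(diphenyl)silyl]oxy}methyl)-2-(4-hydroxy-3,5-dimethoxyphenyl)-7-methoxy-2,3-dihydro-1-benzofuran-5-carbaldehyde, via p-quinone methide 10 (not isolated)
Conditions: TRIP (10 mol %, the enantiomer that delivers (2R,3S)-11), 5 Å MS, toluene (0.02 M), 40 °C; Et3N quench at full conversion
Reagents that add atoms: none
Why: Proposed new method: an enantioselective, redox-neutral cycloisomerisation by asymmetric Brønsted acid catalysis, ending in an intramolecular oxa-1,6-conjugate addition. The chiral phosphoric acid tautomerises the 4-hydroxystilbene unit of 9 (a vinylogous phenol) by protonating the alkene carbon that bears ring A while taking up the phenolic proton, giving p-quinone methide 10; this is reversible, so the new centre is set under catalyst control and can be corrected through achiral 9. The phosphate then bridges the quinone methide carbonyl and the ring A phenol in a 5-exo-trig oxa-1,6-addition that forms the C2–O bond, the matched epimer of 10 closing faster and the aryl group settling trans to the silyloxymethyl group, so C2 (R) and C3 (S) are both fixed when the ring closes. The formyl group makes the ring A phenol a poor donor, which disfavours the competing ortho-quinone methide. The closest known chemistry is the chiral phosphoric acid-catalysed 1,6-addition to p-quinone methides formed in situ from p-hydroxybenzyl alcohols, acid-catalysed hydroalkoxylation of hydroxystyrenes, and the phenylcoumaran ring closure of lignan biosynthesis.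

Step 6
Reactants: 11 (2R,3S)-3-({[tert-butyl(diphenyl)silyl]oxy}methyl)-2-(4-hydroxy-3,5-dimethoxyphenyl)-7-methoxy-2,3-dihydro-1-benzofuran-5-carbaldehyde
Product: 12 4-[(2R,3S)-3-({[tert-butyl(diphenyl)silyl]oxy}methyl)-5-ethenyl-7-methoxy-2,3-dihydro-1-benzofuran-2-yl]-2,6-dimethoxyphenol
Conditions: Ph3PCH3Br (3.2 equiv), KOt-Bu (3.2 equiv), THF, −78 to 0 °C
Reagents that add atoms: methyltriphenylphosphonium bromide, C[P+](c1ccccc1)(c1ccccc1)c1ccccc1.[Br-]
Why: Wittig methylenation of the aryl aldehyde with excess ylide (one equivalent is held by the phenol); the low temperature keeps the phenoxide from opening the benzylic aryl ether, and neither stereocentre is touched.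

Step 7
Reactants: 12 4-[(2R,3S)-3-({[tert-butyl(diphenyl)silyl]oxy}methyl)-5-ethenyl-7-methoxy-2,3-dihydro-1-benzofuran-2-yl]-2,6-dimethoxyphenol; 13 5-iodoresorcinol (5-iodobenzene-1,3-diol)
Product: 14 5-[(E)-2-{(2R,3S)-3-({[tert-butyl(diphenyl)silyl]oxy}methyl)-2-(4-hydroxy-3,5-dimethoxyphenyl)-7-methoxy-2,3-dihydro-1-benzofuran-5-yl}ethenyl]benzene-1,3-diol
Conditions: 13, Pd(OAc)2, P(o-tol)3, Et3N, DMF, 90 °C
Reagents that add atoms: none
Why: Mizoroki–Heck reaction of the electron-rich styrene with the aryl iodide gives the (E)-stilbene by β-arylation and syn β-hydride elimination; free phenols are tolerated and the stereocentres are remote from the reacting alkene.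

Step 8
Reactants: 14 5-[(E)-2-{(2R,3S)-3-({[tert-butyl(diphenyl)silyl]oxy}methyl)-2-(4-hydroxy-3,5-dimethoxyphenyl)-7-methoxy-2,3-dihydro-1-benzofuran-5-yl}ethenyl]benzene-1,3-diol
Product: 15 Gnetucleistol F, 5-[(E)-2-{(2R,3S)-2-(4-hydroxy-3,5-dimethoxyphenyl)-3-(hydroxymethyl)-7-methoxy-2,3-dihydro-1-benzofuran-5-yl}ethenyl]benzene-1,3-diol
Conditions: Bu4NF, AcOH, THF, 0 °C to rt
Reagents that add atoms: none
Why: Fluoride-mediated silyl ether cleavage buffered with acetic acid, which avoids phenoxide-triggered ring opening and leaves the stilbene and both stereocentres untouched.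

## Compound list

1 | syringaldehyde (4-hydroxy-3,5-dimethoxybenzaldehyde) | COc1cc(C=O)cc(OC)c1O | starting material
2 | ethyl (triphenylphosphoranylidene)acetate | CCOC(=O)C=P(c1ccccc1)(c1ccccc1)c1ccccc1 | starting material
3 | ethyl bromo(triphenylphosphoranylidene)acetate (bromo ylide) | CCOC(=O)C(Br)=P(c1ccccc1)(c1ccccc1)c1ccccc1 | intermediate
4 | ethyl (Z)-2-bromo-3-(4-hydroxy-3,5-dimethoxyphenyl)prop-2-enoate | CCOC(=O)/C(Br)=C/c1cc(OC)c(O)c(OC)c1 | intermediate
5 | 4-[(Z)-2-bromo-3-hydroxyprop-1-en-1-yl]-2,6-dimethoxyphenol | OC/C(Br)=C/c1cc(OC)c(O)c(OC)c1 | intermediate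
6 | 4-[(Z)-2-bromo-3-{[tert-butyl(diphenyl)silyl]oxy}prop-1-en-1-yl]-2,6-dimethoxyphenol | CC(C)(C)[Si](c1ccccc1)(c1ccccc1)OC/C(Br)=C/c1cc(OC)c(O)c(OC)c1 | intermediate
7 | 5-iodovanillin (4-hydroxy-3-iodo-5-methoxybenzaldehyde) | COc1cc(C=O)cc(I)c1O | starting material
8 | 4-hydroxy-3-methoxy-5-(4,4,5,5-tetramethyl-1,3,2-dioxaborolan-2-yl)benzaldehyde | COc1cc(C=O)cc(B2OC(C)(C)C(C)(C)O2)c1O | intermediate
9 | 4-hydroxy-3-methoxy-5-[(E)-3-{[tert-butyl(diphenyl)silyl]oxy}-1-(4-hydroxy-3,5-dimethoxyphenyl)prop-1-en-2-yl]benzaldehyde (aryl groups cis) | COc1cc(C=O)cc(c1O)/C(CO[Si](c1ccccc1)(c1ccccc1)C(C)(C)C)=C\c1cc(OC)c(O)c(OC)c1 | intermediate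
10 | 4-hydroxy-3-methoxy-5-[(2S)-1-{[tert-butyl(diphenyl)silyl]oxy}-3-(3,5-dimethoxy-4-oxocyclohexa-2,5-dien-1-ylidene)propan-2-yl]benzaldehyde (p-quinone methide) | COc1cc(C=O)cc(c1O)[C@H](C=C1C=C(OC)C(=O)C(OC)=C1)CO[Si](c1ccccc1)(c1ccccc1)C(C)(C)C | intermediate
11 | (2R,3S)-3-({[tert-butyl(diphenyl)silyl]oxy}methyl)-2-(4-hydroxy-3,5-dimethoxyphenyl)-7-methoxy-2,3-dihydro-1-benzofuran-5-carbaldehyde (2,3-trans) | COc1cc([C@@H]2Oc3c(OC)cc(C=O)cc3[C@H]2CO[Si](c4ccccc4)(c5ccccc5)C(C)(C)C)cc(OC)c1O | intermediate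
12 | 4-[(2R,3S)-3-({[tert-butyl(diphenyl)silyl]oxy}methyl)-5-ethenyl-7-methoxy-2,3-dihydro-1-benzofuran-2-yl]-2,6-dimethoxyphenol | COc1cc([C@@H]2Oc3c(OC)cc(C=C)cc3[C@H]2CO[Si](c4ccccc4)(c5ccccc5)C(C)(C)C)cc(OC)c1O | intermediate
13 | 5-iodoresorcinol (5-iodobenzene-1,3-diol) | Oc1cc(O)cc(I)c1 | starting material
14 | 5-[(E)-2-{(2R,3S)-3-({[tert-butyl(diphenyl)silyl]oxy}methyl)-2-(4-hydroxy-3,5-dimethoxyphenyl)-7-methoxy-2,3-dihydro-1-benzofuran-5-yl}ethenyl]benzene-1,3-diol | COc1cc([C@@H]2Oc3c(OC)cc(/C=C/c4cc(O)cc(O)c4)cc3[C@H]2CO[Si](c5ccccc5)(c6ccccc6)C(C)(C)C)cc(OC)c1O | intermediate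
15 | Gnetucleistol F, 5-[(E)-2-{(2R,3S)-2-(4-hydroxy-3,5-dimethoxyphenyl)-3-(hydroxymethyl)-7-methoxy-2,3-dihydro-1-benzofuran-5-yl}ethenyl]benzene-1,3-diol | COc1cc([C@@H]2Oc3c(OC)cc(/C=C/c4cc(O)cc(O)c4)cc3[C@H]2CO)cc(OC)c1O | target

## Step count and risks

Total step count: 8. Longest linear sequence: 8 steps (syringaldehyde 1 to 15); 7 and 13 are bought.

Steps most likely to fail:

1. Step 5 (the proposed new cycloisomerisation). The acid may be too weak to reach quinone methide 10, and ring closure is estimated to be downhill by only a few kcal/mol. Background closure, protonation at the other alkene carbon or allylic ionisation of the silyl ether could lower yield or ee, and the product can racemise slowly through 9 if left on the catalyst. Fallback (known chemistry), setting out from 9 and coming back at 11: the trisubstituted alkene of 9 is hydrogenated enantioselectively with an iridium phosphinooxazoline catalyst, [Ir(cod)(L)]BArF (L = tert-butyl-PHOX, antipode chosen to give the S centre), H2 (50 bar), CH2Cl2, to the saturated aldehyde 4-hydroxy-3-methoxy-5-[(2S)-1-{[tert-butyl(diphenyl)silyl]oxy}-3-(4-hydroxy-3,5-dimethoxyphenyl)propan-2-yl]benzaldehyde F1. DDQ (1.05 equiv, dioxane, rt; Ag2O as alternative) then dehydrogenates the 4-hydroxy-3,5-dimethoxybenzyl position to quinone methide 10 with C3 already fixed, and the ring A phenol closes it to trans-11.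

2. Step 4 (one-pot borylation and Suzuki coupling). The ortho-hydroxy aryl boronate 8 may protodeboronate in hot aqueous base before it couples with the hindered alkenyl bromide. Fallback, setting out from 6 and coming back at 9: the roles are exchanged so that the partner prone to protodeboronation carries the halogen. Bromide 6 is borylated (B2pin2, PdCl2(dppf), KOAc, dioxane, 80 °C) to the isolable alkenyl boronate 4-[(E)-3-{[tert-butyl(diphenyl)silyl]oxy}-2-(4,4,5,5-tetramethyl-1,3,2-dioxaborolan-2-yl)prop-1-en-1-yl]-2,6-dimethoxyphenol F2, which is purified and coupled with 7 (Pd(OAc)2, SPhos, K3PO4, toluene/H2O, 80 °C) to give 9.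

3. Step 7 (Heck coupling on a polyphenol). α-Arylation of the electron-rich styrene, catalyst inhibition by the free phenols or partial opening of the benzylic ether at 90 °C could erode the yield. Fallback, setting out from 11 and coming back at 15: the stilbene is made by carbonyl olefination instead, bypassing 12 and 14. Horner–Wadsworth–Emmons reaction of 11 with the known phosphonate diethyl {[3,5-bis(tert-butyldimethylsilyloxy)phenyl]methyl}phosphonate F3 (KOt-Bu, 2.2 equiv, THF, −78 to 0 °C) gives the (E)-stilbene 4-[(2R,3S)-5-[(E)-2-{3,5-bis[(tert-butyldimethylsilyl)oxy]phenyl}ethenyl]-3-({[tert-butyl(diphenyl)silyl]oxy}methyl)-7-methoxy-2,3-dihydro-1-benzofuran-2-yl]-2,6-dimethoxyphenol F4. Bu4NF/AcOH in THF then removes all three silyl groups to give 15.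

## Further compounds

F1 | step 5 | 4-hydroxy-3-methoxy-5-[(2S)-1-{[tert-butyl(diphenyl)silyl]oxy}-3-(4-hydroxy-3,5-dimethoxyphenyl)propan-2-yl]benzaldehyde | COc1cc(C=O)cc(c1O)[C@H](Cc1cc(OC)c(O)c(OC)c1)CO[Si](c1ccccc1)(c1ccccc1)C(C)(C)C
F2 | step 4 | 4-[(E)-3-{[tert-butyl(diphenyl)silyl]oxy}-2-(4,4,5,5-tetramethyl-1,3,2-dioxaborolan-2-yl)prop-1-en-1-yl]-2,6-dimethoxyphenol | CC(C)(C)[Si](c1ccccc1)(c1ccccc1)OC/C(B1OC(C)(C)C(C)(C)O1)=C/c1cc(OC)c(O)c(OC)c1
F3 | step 7 | diethyl {[3,5-bis(tert-butyldimethylsilyloxy)phenyl]methyl}phosphonate | CCOP(=O)(Cc1cc(O[Si](C)(C)C(C)(C)C)cc(O[Si](C)(C)C(C)(C)C)c1)OCC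
F4 | step 7 | 4-[(2R,3S)-5-[(E)-2-{3,5-bis[(tert-butyldimethylsilyl)oxy]phenyl}ethenyl]-3-({[tert-butyl(diphenyl)silyl]oxy}methyl)-7-methoxy-2,3-dihydro-1-benzofuran-2-yl]-2,6-dimethoxyphenol | COc1cc([C@@H]2Oc3c(OC)cc(/C=C/c4cc(O[Si](C)(C)C(C)(C)C)cc(O[Si](C)(C)C(C)(C)C)c4)cc3[C@H]2CO[Si](c5ccccc5)(c6ccccc6)C(C)(C)C)cc(OC)c1O
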